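**Plan**
Cuts (germacrane numbering, lactone oxygen on C8): the C15–O ester, the C11=C13 methylene, C9–C10 (ring closure, together with the C12–O8 lactone bond), C5–C6, C7–C8 and C3–C4.
Forward: a (Z)-alkenyl iodide (C1–C5, C14, C15; carbomagnesiation of propargyl alcohol) is joined at C5–C6 to a butanolide aldehyde (C6–C9, C11, C12; aldol and lactonisation), and the lactone is then opened to a C8–C9 epoxy ester.
Enabling feature: the homoallylic array O8–C8–C9H2–C10(Me)=C1H, where the ten-membered ring meets the γ-lactone. A C8–C9 epoxide and the 2-alkyne C10≡C1 of the same chain are coupled reductively on nickel; this closes the carbocycle at C9–C10, sets the (E)-C1=C10 alkene and frees O8 to re-form the lactone.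
End game: α-methylenation, unmasking of C15–OH, acylation with (E)-2-(acetoxymethyl)but-2-enoic acid, desilylation of O6.
Stereochemistry: C7 and C8 from an auxiliary-controlled syn-aldol (trans-lactone); C6 from Felkin–Anh addition to the C6 aldehyde; C4=C5 from anti-carbomagnesiation/iodination; C1=C10 from syn addition in the ring closure; the side-chain alkene from thermodynamic allylic acetate transposition.

Key step: step 10

Remark: positions are numbered as in germacranolides (C12 lactone carbonyl, C13 exocyclic methylene, C14 and C15 on C10 and C4); anhydrous chloroacetaldehyde is taken to be obtained by drying and distilling the commercial aqueous solution.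

**Route**

Step 1
Reactants: 1 5-bromopent-2-yne; 2 prop-2-yn-1-ol
Product: 4 (2Z)-3-iodo-2-(pent-3-yn-1-yl)prop-2-en-1-ol, via pent-3-yn-1-ylmagnesium bromide 3 (not isolated)
Conditions: Mg, THF, 23 °C; then 2, CuI (10 mol%), Et2O/THF, −10 → 23 °C; then I2, −40 → 0 °C
Reagents that add atoms: iodine ([I][I])
Why: Copper-catalysed anti-carbomagnesiation of the propargylic alkoxide puts the pentynyl group on C4 and magnesium on C5 in a five-membered chelate, so iodinolysis should give the (Z)-iodide with iodine cis to CH2OH, the geometry needed for C4=C5.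

Step 2
Reactants: 4 (2Z)-3-iodo-2-(pent-3-yn-1-yl)prop-2-en-1-ol
Product: 5 1-({[(2Z)-3-iodo-2-(pent-3-yn-1-yl)prop-2-en-1-yl]oxy}methyl)-4-methoxybenzene
Conditions: NaH, 4-methoxybenzyl chloride, Bu4NI (cat.), THF/DMF, 0 → 23 °C
Reagents that add atoms: 4-methoxybenzyl chloride (COc1ccc(CCl)cc1)
Why: Williamson etherification of the primary allylic alkoxide masks C15–OH as a p-methoxybenzyl ether that can later be removed oxidatively beside a silyl ether.

Step 3
Reactants: 6 (4R)-4-benzyl-1,3-oxazolidin-2-one; 7 methyl 4-chloro-4-oxobutanoate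
Product: 8 methyl 4-[(4R)-4-benzyl-2-oxo-1,3-oxazolidin-3-yl]-4-oxobutanoate
Conditions: n-BuLi, THF, −78 °C; then 7, −78 → 0 °C
Reagents that add atoms: none
Why: N-acylation of the lithiated oxazolidinone by the acid chloride is a standard imide formation and leaves the methyl ester untouched.

Step 4
Reactants: 8 methyl 4-[(4R)-4-benzyl-2-oxo-1,3-oxazolidin-3-yl]-4-oxobutanoate; 9 chloroacetaldehyde
Product: 11 (4R)-4-benzyl-3-{[(2R,3R)-2-(chloromethyl)-5-oxooxolan-3-yl]carbonyl}-1,3-oxazolidin-2-one, via syn-aldol hydroxy ester 10 (not isolated)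
Conditions: Bu2BOTf, i-Pr2NEt, CH2Cl2, −78 → 0 °C; 9 (freshly distilled), −78 → 0 °C; pH 7 buffer, MeOH, H2O2, 0 °C; then PPTS (cat.), toluene, 60 °C
Reagents that add atoms: none
Why: Evans syn-aldol reaction, in which the (Z)-boron enolate of the imide adds through a Zimmerman–Traxler chair with one face shielded by the (R)-benzyl auxiliary, should set C7 and C8 syn, and the C8 hydroxyl then closes onto the C12 ester to give the trans-lactone.

Step 5
Reactants: 11 (4R)-4-benzyl-3-{[(2R,3R)-2-(chloromethyl)-5-oxooxolan-3-yl]carbonyl}-1,3-oxazolidin-2-one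
Product: 12 S-ethyl (2R,3R)-2-(chloromethyl)-5-oxooxolane-3-carbothioate
Conditions: EtSH, n-BuLi (gives LiSEt), THF, −78 → 0 °C
Reagents that add atoms: ethanethiol (CCS)
Why: Thiolysis of the N-acyl oxazolidinone by lithium ethanethiolate should cleave the exocyclic imide carbonyl selectively, releasing the auxiliary and giving a thioester ready for reduction.

Step 6
Reactants: 12 S-ethyl (2R,3R)-2-(chloromethyl)-5-oxooxolane-3-carbothioate
Product: 13 (2R,3R)-2-(chloromethyl)-5-oxooxolane-3-carbaldehyde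
Conditions: Et3SiH, 10% Pd/C, acetone, 23 °C; crude aldehyde used at once
Reagents that add atoms: none
Why: Fukuyama reduction (palladium-catalysed hydrosilane reduction of a thioester) should stop at the aldehyde and tolerate the lactone and the alkyl chloride.

Step 7
Reactants: 5 1-({[(2Z)-3-iodo-2-(pent-3-yn-1-yl)prop-2-en-1-yl]oxy}methyl)-4-methoxybenzene; 13 (2R,3R)-2-(chloromethyl)-5-oxooxolane-3-carbaldehyde
Product: 15 (4S,5R)-5-(chloromethyl)-4-[(1R,2Z)-1-hydroxy-3-{[(4-methoxybenzyl)oxy]methyl}oct-2-en-6-yn-1-yl]oxolan-2-one, via alkenylchromium dichloride 14 (not isolated)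
Conditions: CrCl2 (4 equiv), NiCl2 (1 mol%), DMSO/THF, 23 °C
Reagents that add atoms: none
Why: Nozaki–Hiyama–Kishi coupling, in which the alkenylchromium species from 5 adds chemoselectively to the aldehyde, should follow Felkin–Anh attack anti to the C8 branch of the ring and so set (6R), syn to the C7–C11 bond, with retention of the C4=C5 geometry.

Step 8
Reactants: 15 (4S,5R)-5-(chloromethyl)-4-[(1R,2Z)-1-hydroxy-3-{[(4-methoxybenzyl)oxy]methyl}oct-2-en-6-yn-1-yl]oxolan-2-one
Product: 16 (4R,5R)-4-[(1R,2Z)-1-{[tert-butyl(dimethyl)silyl]oxy}-3-{[(4-methoxybenzyl)oxy]methyl}oct-2-en-6-yn-1-yl]-5-(chloromethyl)oxolan-2-one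
Conditions: TBSOTf, 2,6-lutidine, CH2Cl2, −78 → 0 °C
Reagents that add atoms: tert-butyldimethylsilyl triflate (CC(C)(C)[Si](C)(C)OS(=O)(=O)C(F)(F)F)
Why: Silylation of the secondary allylic alcohol with the silyl triflate protects O6 before base is used, so that only O8 can act as a nucleophile in the next steps.

Step 9
Reactants: 16 (4R,5R)-4-[(1R,2Z)-1-{[tert-butyl(dimethyl)silyl]oxy}-3-{[(4-methoxybenzyl)oxy]methyl}oct-2-en-6-yn-1-yl]-5-(chloromethyl)oxolan-2-one
Product: 17 methyl (3R,4R,5Z)-4-{[tert-butyl(dimethyl)silyl]oxy}-6-{[(4-methoxybenzyl)oxy]methyl}-3-[(2R)-oxiran-2-yl]undec-5-en-9-ynoate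
Conditions: K2CO3, MeOH, 0 → 23 °C
Reagents that add atoms: methanol (CO)
Why: Base-mediated methanolysis of the γ-lactone frees the C8 alkoxide, which displaces the neighbouring chloride (intramolecular Williamson reaction) irreversibly and with retention at C8 to give the terminal epoxide.

Step 10
Reactants: 17 methyl (3R,4R,5Z)-4-{[tert-butyl(dimethyl)silyl]oxy}-6-{[(4-methoxybenzyl)oxy]methyl}-3-[(2R)-oxiran-2-yl]undec-5-en-9-ynoate
Product: 19 (3aR,4R,5Z,9E,11aS)-4-{[tert-butyl(dimethyl)silyl]oxy}-6-{[(4-methoxybenzyl)oxy]methyl}-10-methyl-3a,4,7,8,11,11a-hexahydrocyclodeca[b]furan-2(3H)-one, via macrocyclic hydroxy ester 18 (not isolated)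
Conditions: Ni(cod)2 (20 mol%), PBu3 (40 mol%), Et3B (3 equiv), toluene, slow addition of 17 to 0.003 M, 23 → 50 °C; NH4Cl (aq); then PPTS (cat.), CH2Cl2, 23 °C
Reagents that add atoms: none
Why: Proposed new method: zerovalent nickel with PBu3 is expected to open the terminal epoxide at C9 and to insert the tethered 2-alkyne syn into the Ni–C9 bond, giving an oxanickelacycle with C9 bound to the methyl-bearing alkyne carbon C10; ethyl transfer from Et3B, β-hydride elimination and C–H reductive elimination then place hydrogen on C1 cis to C9, which is the (E)-C1=C10 alkene, and the O8 borinate lactonises onto the C12 ester on work-up. The closest known reaction type is the nickel-catalysed reductive coupling of alkynes with epoxides (between two molecules and for small rings), together with the nickel-catalysed reductive macrocyclisation of ynals; a dialkyl alkyne and a ten-membered ring go beyond both. The carbocycle closes in the endo mode at the alkyne (both alkyne carbons end up in the ring) with attack at the terminal epoxide carbon, and the γ-lactone closes 5-exo-trig by O8 onto C12. No stereocentre is formed: C8 keeps its configuration because its C–O bond is not broken, C6 and C7 are spectators, and the alkene geometry follows from syn addition across the alkyne. The step needs bond formation at C10 and not C1, at C9 and not C8, and ring closure in preference to oligomerisation; the small methyl substituent and the unhindered CH2 terminus should favour the first two, and binding of both termini to one nickel centre together with slow addition at high dilution the third.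

Step 11
Reactants: 19 (3aR,4R,5Z,9E,11aS)-4-{[tert-butyl(dimethyl)silyl]oxy}-6-{[(4-methoxybenzyl)oxy]methyl}-10-methyl-3a,4,7,8,11,11a-hexahydrocyclodeca[b]furan-2(3H)-one
Product: 22 (3aR,4R,5Z,9E,11aS)-4-{[tert-butyl(dimethyl)silyl]oxy}-6-{[(4-methoxybenzyl)oxy]methyl}-10-methyl-3-methylidene-3a,4,7,8,11,11a-hexahydrocyclodeca[b]furan-2(3H)-one, via Mannich base 20 (not isolated), via trimethylammonium iodide 21 (not isolated)
Conditions: LiN(i-Pr)2, THF, −78 °C; Me2N=CH2 I, −78 → 0 °C; crude amine: MeI, MeOH, 23 °C; then NaHCO3 (aq), EtOAc, 23 °C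
Reagents that add atoms: N,N-dimethylmethyleneiminium iodide (C=[N+](C)C.[I-])
Why: Mannich reaction of the lactone lithium enolate with the iminium salt, then quaternisation and Hofmann-type elimination, is the standard α-methylenation of γ-lactones, and the C11 configuration is irrelevant because C11 becomes sp2.

Step 12
Reactants: 22 (3aR,4R,5Z,9E,11aS)-4-{[tert-butyl(dimethyl)silyl]oxy}-6-{[(4-methoxybenzyl)oxy]methyl}-10-methyl-3-methylidene-3a,4,7,8,11,11a-hexahydrocyclodeca[b]furan-2(3H)-one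
Product: 23 (3aR,4R,5Z,9E,11aS)-4-{[tert-butyl(dimethyl)silyl]oxy}-6-(hydroxymethyl)-10-methyl-3-methylidene-3a,4,7,8,11,11a-hexahydrocyclodeca[b]furan-2(3H)-one
Conditions: DDQ, CH2Cl2/pH 7 buffer (10:1), 0 °C
Reagents that add atoms: none
Why: Oxidative cleavage of the p-methoxybenzyl ether by DDQ (hydride abstraction, then hydrolysis of the oxocarbenium ion) should free only the primary allylic C15–OH.

Step 13
Reactants: 24 tert-butyl prop-2-enoate; 25 acetaldehyde
Product: 26 tert-butyl 3-hydroxy-2-methylidenebutanoate (racemic)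
Conditions: DABCO (30 mol%), neat, 23 °C
Reagents that add atoms: none
Why: Morita–Baylis–Hillman reaction of the acrylate with acetaldehyde gives the racemic allylic alcohol, whose stereocentre is destroyed in the next step.

Step 14
Reactants: 26 tert-butyl 3-hydroxy-2-methylidenebutanoate
Product: 28 tert-butyl (2E)-2-[(acetyloxy)methyl]but-2-enoate, via secondary acetate 27 (not isolated)
Conditions: Ac2O, Et3N, DMAP (cat.), CH2Cl2, 0 → 23 °C; then DABCO (20 mol%), THF, 66 °C
Reagents that add atoms: acetic anhydride (CC(=O)OC(C)=O)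
Why: Acetylation followed by amine-catalysed 1,3-transposition of the allylic acetate (two SN2′ steps) should give the thermodynamically favoured trisubstituted (E)-enoate with the methyl group trans to the ester.

Step 15
Reactants: 28 tert-butyl (2E)-2-[(acetyloxy)methyl]but-2-enoate
Product: 29 (2E)-2-[(acetyloxy)methyl]but-2-enoic acid
Conditions: CF3CO2H/CH2Cl2 (1:3), 0 → 23 °C
Reagents that add atoms: none
Why: Acidolysis of the tert-butyl ester with loss of isobutene frees the carboxylic acid without touching the primary acetate.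

Step 16
Reactants: 23 (3aR,4R,5Z,9E,11aS)-4-{[tert-butyl(dimethyl)silyl]oxy}-6-(hydroxymethyl)-10-methyl-3-methylidene-3a,4,7,8,11,11a-hexahydrocyclodeca[b]furan-2(3H)-one; 29 (2E)-2-[(acetyloxy)methyl]but-2-enoic acid
Product: 30 [(3aR,4R,5Z,9E,11aS)-4-{[tert-butyl(dimethyl)silyl]oxy}-10-methyl-3-methylidene-2-oxo-2,3,3a,4,7,8,11,11a-octahydrocyclodeca[b]furan-6-yl]methyl (2E)-2-[(acetyloxy)methyl]but-2-enoate
Conditions: EDC·HCl, DMAP (cat.), CH2Cl2, 0 → 23 °C
Reagents that add atoms: none
Why: Steglich esterification (carbodiimide activation, acyl transfer by DMAP) acylates the only free hydroxyl, the primary allylic C15–OH.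

Step 17
Reactants: 30 [(3aR,4R,5Z,9E,11aS)-4-{[tert-butyl(dimethyl)silyl]oxy}-10-methyl-3-methylidene-2-oxo-2,3,3a,4,7,8,11,11a-octahydrocyclodeca[b]furan-6-yl]methyl (2E)-2-[(acetyloxy)methyl]but-2-enoate
Product: 31 [(3aS,4R,5Z,9E,11aS)-4-hydroxy-10-methyl-3-methylidene-2-oxo-2,3,3a,4,7,8,11,11a-octahydrocyclodeca[b]furan-6-yl]methyl (2E)-2-[(acetyloxy)methyl]but-2-enoate
Conditions: HF·pyridine, pyridine, THF, 0 → 23 °C
Reagents that add atoms: none
Why: Fluoride-mediated desilylation under buffered conditions should remove the silyl group from O6 while the α-methylene lactone, the acetate and the enoate survive.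

**Compound list**
(The spatial arrangement at C6, C7 and C8 is the same from 15 to 31; some CIP descriptors change only because substituent priorities change.)

1 | 5-bromopent-2-yne | CC#CCCBr | starting material
2 | prop-2-yn-1-ol | C#CCO | starting material
3 | pent-3-yn-1-ylmagnesium bromide | CC#CCC[Mg]Br | intermediate
4 | (2Z)-3-iodo-2-(pent-3-yn-1-yl)prop-2-en-1-ol | OC/C(CCC#CC)=C\I | intermediate
5 | 1-({[(2Z)-3-iodo-2-(pent-3-yn-1-yl)prop-2-en-1-yl]oxy}methyl)-4-methoxybenzene | COc1ccc(COC/C(CCC#CC)=C\I)cc1 | intermediate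
6 | (4R)-4-benzyl-1,3-oxazolidin-2-one | O=C1N[C@H](Cc2ccccc2)CO1 | starting material
7 | methyl 4-chloro-4-oxobutanoate | COC(=O)CCC(Cl)=O | starting material
8 | methyl 4-[(4R)-4-benzyl-2-oxo-1,3-oxazolidin-3-yl]-4-oxobutanoate | COC(=O)CCC(=O)N1[C@H](Cc2ccccc2)COC1=O | intermediate
9 | chloroacetaldehyde | ClCC=O | starting material
10 | methyl (3R,4R)-3-{[(4R)-4-benzyl-2-oxo-1,3-oxazolidin-3-yl]carbonyl}-5-chloro-4-hydroxypentanoate | COC(=O)C[C@@H](C(=O)N1[C@H](Cc2ccccc2)COC1=O)[C@@H](O)CCl | intermediate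
11 | (4R)-4-benzyl-3-{[(2R,3R)-2-(chloromethyl)-5-oxooxolan-3-yl]carbonyl}-1,3-oxazolidin-2-one (trans-lactone) | O=C1C[C@@H](C(=O)N2[C@H](Cc3ccccc3)COC2=O)[C@H](CCl)O1 | intermediate
12 | S-ethyl (2R,3R)-2-(chloromethyl)-5-oxooxolane-3-carbothioate | O=C1C[C@@H](C(=O)SCC)[C@H](CCl)O1 | intermediate
13 | (2R,3R)-2-(chloromethyl)-5-oxooxolane-3-carbaldehyde | O=C1C[C@@H](C=O)[C@H](CCl)O1 | intermediate
14 | {(1Z)-3-[(4-methoxybenzyl)oxy]-2-(pent-3-yn-1-yl)prop-1-en-1-yl}chromium dichloride | COc1ccc(COC/C(CCC#CC)=C\[Cr](Cl)Cl)cc1 | intermediate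
15 | (4S,5R)-5-(chloromethyl)-4-[(1R,2Z)-1-hydroxy-3-{[(4-methoxybenzyl)oxy]methyl}oct-2-en-6-yn-1-yl]oxolan-2-one | O=C1C[C@@H]([C@H](O)/C=C(/CCC#CC)COCc2ccc(OC)cc2)[C@H](CCl)O1 | intermediate
16 | (4R,5R)-4-[(1R,2Z)-1-{[tert-butyl(dimethyl)silyl]oxy}-3-{[(4-methoxybenzyl)oxy]methyl}oct-2-en-6-yn-1-yl]-5-(chloromethyl)oxolan-2-one | O=C1C[C@@H]([C@H](O[Si](C)(C)C(C)(C)C)/C=C(/CCC#CC)COCc2ccc(OC)cc2)[C@H](CCl)O1 | intermediate
17 | methyl (3R,4R,5Z)-4-{[tert-butyl(dimethyl)silyl]oxy}-6-{[(4-methoxybenzyl)oxy]methyl}-3-[(2R)-oxiran-2-yl]undec-5-en-9-ynoate | COC(=O)C[C@@H]([C@H](O[Si](C)(C)C(C)(C)C)/C=C(/CCC#CC)COCc1ccc(OC)cc1)[C@@H]1CO1 | intermediate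
18 | methyl [(1R,2R,3Z,7E,10S)-2-{[tert-butyl(dimethyl)silyl]oxy}-10-hydroxy-4-{[(4-methoxybenzyl)oxy]methyl}-8-methylcyclodeca-3,7-dien-1-yl]acetate | COC(=O)C[C@@H]1[C@@H](O)C/C(C)=C/CC/C(COCc2ccc(OC)cc2)=C/[C@H]1O[Si](C)(C)C(C)(C)C | intermediate
19 | (3aR,4R,5Z,9E,11aS)-4-{[tert-butyl(dimethyl)silyl]oxy}-6-{[(4-methoxybenzyl)oxy]methyl}-10-methyl-3a,4,7,8,11,11a-hexahydrocyclodeca[b]furan-2(3H)-one | O=C1O[C@H]2C/C(C)=C/CC/C(COCc3ccc(OC)cc3)=C/[C@@H](O[Si](C)(C)C(C)(C)C)[C@@H]2C1 | intermediate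
20 | 19 carrying a (dimethylamino)methyl group on C3 of the lactone (C3 epimers) | CN(C)CC1C(=O)O[C@H]2C/C(C)=C/CC/C(COCc3ccc(OC)cc3)=C/[C@@H](O[Si](C)(C)C(C)(C)C)[C@H]12 | intermediate
21 | N-methyl quaternary ammonium iodide of 20 (C3 epimers) | [I-].C[N+](C)(C)CC1C(=O)O[C@H]2C/C(C)=C/CC/C(COCc3ccc(OC)cc3)=C/[C@@H](O[Si](C)(C)C(C)(C)C)[C@H]12 | intermediate
22 | (3aR,4R,5Z,9E,11aS)-4-{[tert-butyl(dimethyl)silyl]oxy}-6-{[(4-methoxybenzyl)oxy]methyl}-10-methyl-3-methylidene-3a,4,7,8,11,11a-hexahydrocyclodeca[b]furan-2(3H)-one | C=C1C(=O)O[C@H]2C/C(C)=C/CC/C(COCc3ccc(OC)cc3)=C/[C@@H](O[Si](C)(C)C(C)(C)C)[C@H]12 | intermediate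
23 | (3aR,4R,5Z,9E,11aS)-4-{[tert-butyl(dimethyl)silyl]oxy}-6-(hydroxymethyl)-10-methyl-3-methylidene-3a,4,7,8,11,11a-hexahydrocyclodeca[b]furan-2(3H)-one | C=C1C(=O)O[C@H]2C/C(C)=C/CC/C(CO)=C/[C@@H](O[Si](C)(C)C(C)(C)C)[C@H]12 | intermediate
24 | tert-butyl prop-2-enoate | C=CC(=O)OC(C)(C)C | starting material
25 | acetaldehyde | CC=O | starting material
26 | tert-butyl 3-hydroxy-2-methylidenebutanoate (racemic) | CC(O)C(=C)C(=O)OC(C)(C)C | intermediate
27 | tert-butyl 3-(acetyloxy)-2-methylidenebutanoate (racemic) | CC(OC(C)=O)C(=C)C(=O)OC(C)(C)C | intermediate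
28 | tert-butyl (2E)-2-[(acetyloxy)methyl]but-2-enoate | C/C=C(\COC(C)=O)C(=O)OC(C)(C)C | intermediate
29 | (2E)-2-[(acetyloxy)methyl]but-2-enoic acid | C/C=C(\COC(C)=O)C(O)=O | intermediate
30 | [(3aR,4R,5Z,9E,11aS)-4-{[tert-butyl(dimethyl)silyl]oxy}-10-methyl-3-methylidene-2-oxo-2,3,3a,4,7,8,11,11a-octahydrocyclodeca[b]furan-6-yl]methyl (2E)-2-[(acetyloxy)methyl]but-2-enoate | C=C1C(=O)O[C@H]2C/C(C)=C/CC/C(COC(=O)/C(=C/C)COC(C)=O)=C/[C@@H](O[Si](C)(C)C(C)(C)C)[C@H]12 | intermediate
31 | [(3aS,4R,5Z,9E,11aS)-4-hydroxy-10-methyl-3-methylidene-2-oxo-2,3,3a,4,7,8,11,11a-octahydrocyclodeca[b]furan-6-yl]methyl (2E)-2-[(acetyloxy)methyl]but-2-enoate | C=C1C(=O)O[C@H]2C/C(C)=C/CC/C(COC(=O)/C(=C/C)COC(C)=O)=C/[C@@H](O)[C@H]12 | target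

**Count and risks**
Total step count: 17. Longest linear sequence: 12 steps (steps 3 to 12, then 16 and 17).

Steps most likely to fail:

1. Step 10 (Proposed new method). The dialkyl alkyne may be too unreactive towards the epoxide on nickel, bond formation may occur at the other alkyne carbon (C1) and close a nine-membered ring, or chains may couple with each other in place of ring closure. Fallback (known chemistry; sets out from 5 and 12, comes back at 19): C9–C10 is made between two molecules and the ring is closed at C5–C6 by the Nozaki–Hiyama–Kishi reaction already used in step 7. Iodine–lithium exchange on 5 (t-BuLi, Et2O, −78 °C) and silylation (Me3SiCl) should give alkenylsilane F1. Hydrozirconation of its 2-alkyne (Cp2Zr(H)Cl, THF, 23 → 40 °C, zirconium settling on the methyl-bearing carbon) and iodinolysis should give (E)-alkenyl iodide F2. Halide exchange on 12 (NaI, butanone, 80 °C) should give iodomethyl lactone F3. Nickel-catalysed reductive cross-electrophile coupling of F2 with F3 (NiBr2·glyme, 4,4′-di-tert-butyl-2,2′-bipyridine, Mn, N,N-dimethylacetamide, 23 °C) should give thioester F4. Fukuyama reduction (Et3SiH, Pd/C, acetone) should give aldehyde F5, and iododesilylation (N-iodosuccinimide, (CF3)2CHOH, 0 °C) should give alkenyl iodide F6 with retention of geometry. CrCl2 with NiCl2 (cat.) in DMSO/THF at 0.003 M should close the ten-membered ring to allylic alcohol F7, and TBSOTf with 2,6-lutidine then gives 19.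

2. Step 7. Facial selectivity at C6 may be poor or reversed, because the 1,3-relationship to O8 does not reinforce the Felkin–Anh preference, and the β-acyloxy aldehyde may undergo β-elimination before it couples. Fallback (sets out from 5 and 13, comes back at 15): the C6 stereocentre is set by inversion and not by facial control. The coupling is run as in step 7, and if the wrong face is attacked it delivers C6 epimer F8. A Mitsunobu reaction (ClCH2CO2H, PPh3, diisopropyl azodicarboxylate, THF, 0 °C) should convert it with inversion into chloroacetate F9, which thiourea and NaHCO3 in EtOH should cleave to 15 without opening the lactone.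

3. Step 11. Enolisation of the macrocyclic lactone may be incomplete or unselective, and the strained diene may degrade under strong base and during quaternisation. Fallback (sets out from 16, comes back at 20): the aminomethyl group is installed on the simple butanolide before the ring is closed. LiN(i-Pr)2 and then Me2N=CH2 I on 16 should give Mannich base F10, K2CO3 in MeOH should give epoxy ester F11, and the conditions of step 10 should give macrocyclic hydroxy ester F12, which lactonises to 20. Quaternisation and elimination then follow as in step 11.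

**Further compounds**
F1 | step 10 | {(1Z)-3-[(4-methoxybenzyl)oxy]-2-(pent-3-yn-1-yl)prop-1-en-1-yl}(trimethyl)silane | COc1ccc(COC/C(CCC#CC)=C\[Si](C)(C)C)cc1
F2 | step 10 | {(1Z,5E)-6-iodo-2-{[(4-methoxybenzyl)oxy]methyl}hepta-1,5-dien-1-yl}(trimethyl)silane | COc1ccc(COC/C(CC/C=C(/I)C)=C\[Si](C)(C)C)cc1
F3 | step 10 | S-ethyl (2R,3R)-2-(iodomethyl)-5-oxooxolane-3-carbothioate | O=C1C[C@@H](C(=O)SCC)[C@H](CI)O1
F4 | step 10 | S-ethyl (2S,3R)-2-[(2E,6Z)-6-{[(4-methoxybenzyl)oxy]methyl}-2-methyl-7-(trimethylsilyl)hepta-2,6-dien-1-yl]-5-oxooxolane-3-carbothioate | O=C1C[C@@H](C(=O)SCC)[C@H](C/C(C)=C/CC/C(COCc2ccc(OC)cc2)=C/[Si](C)(C)C)O1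
F5 | step 10 | (2S,3R)-2-[(2E,6Z)-6-{[(4-methoxybenzyl)oxy]methyl}-2-methyl-7-(trimethylsilyl)hepta-2,6-dien-1-yl]-5-oxooxolane-3-carbaldehyde | O=C1C[C@@H](C=O)[C@H](C/C(C)=C/CC/C(COCc2ccc(OC)cc2)=C/[Si](C)(C)C)O1
F6 | step 10 | (2S,3R)-2-[(2E,6Z)-7-iodo-6-{[(4-methoxybenzyl)oxy]methyl}-2-methylhepta-2,6-dien-1-yl]-5-oxooxolane-3-carbaldehyde | O=C1C[C@@H](C=O)[C@H](C/C(C)=C/CC/C(COCc2ccc(OC)cc2)=C/I)O1
F7 | step 10 | (3aS,4R,5Z,9E,11aS)-4-hydroxy-6-{[(4-methoxybenzyl)oxy]methyl}-10-methyl-3a,4,7,8,11,11a-hexahydrocyclodeca[b]furan-2(3H)-one | O=C1O[C@H]2C/C(C)=C/CC/C(COCc3ccc(OC)cc3)=C/[C@@H](O)[C@@H]2C1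
F8 | step 7 | (4S,5R)-5-(chloromethyl)-4-[(1S,2Z)-1-hydroxy-3-{[(4-methoxybenzyl)oxy]methyl}oct-2-en-6-yn-1-yl]oxolan-2-one | O=C1C[C@@H]([C@@H](O)/C=C(/CCC#CC)COCc2ccc(OC)cc2)[C@H](CCl)O1
F9 | step 7 | (1R,2Z)-1-[(2R,3S)-2-(chloromethyl)-5-oxooxolan-3-yl]-3-{[(4-methoxybenzyl)oxy]methyl}oct-2-en-6-yn-1-yl chloroacetate | O=C1C[C@@H]([C@H](OC(=O)CCl)/C=C(/CCC#CC)COCc2ccc(OC)cc2)[C@H](CCl)O1
F10 | step 11 | 16 carrying a (dimethylamino)methyl group on C3 of the lactone (C3 epimers) | O=C1C(CN(C)C)[C@@H]([C@H](O[Si](C)(C)C(C)(C)C)/C=C(/CCC#CC)COCc2ccc(OC)cc2)[C@H](CCl)O1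
F11 | step 11 | 17 carrying a (dimethylamino)methyl group on C2 of the ester chain (C2 epimers) | COC(=O)C(CN(C)C)[C@@H]([C@H](O[Si](C)(C)C(C)(C)C)/C=C(/CCC#CC)COCc1ccc(OC)cc1)[C@@H]1CO1
F12 | step 11 | 18 carrying a (dimethylamino)methyl group α to the ester (epimers) | COC(=O)C(CN(C)C)[C@@H]1[C@@H](O)C/C(C)=C/CC/C(COCc2ccc(OC)cc2)=C/[C@H]1O[Si](C)(C)C(C)(C)C
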